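**Strategy.** Everything rests on growing ring A onto a finished, enantiopure ring C. The feature exploited is the alternating oxygenation of ring A. Oxygen sits on C5, C7 and (as O1) C8a, which is the imprint of an acetoacetate-derived 1,3-dioxygenated diene laid across the enol-ether double bond of a 2-aryl-2,3-dihydropyran-4-one, the future C4a=C8a. One operation forms C4a–C5 and C8–C8a, closes the carbocycle and aromatises it by loss of sulfenic acid and alcohol, while C2 stays untouched. The precursor is the (2S)-dihydropyranone from a catalytic asymmetric hetero-Diels–Alder reaction. It bears a p-tolylsulfinyl activating and leaving group at C5 and the silyl-protected threo side chain made by an Evans syn-aldol.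

Key step: step 12

Abbreviation: Ar* = 4-{[(1R,2R)-1-[4-(benzyloxy)phenyl]-1,3-bis(tert-butyldimethylsilyloxy)propan-2-yl]oxy}-3,5-dimethoxyphenyl. Side-chain locants: C7'' is the benzylic carbinol carbon, C8'' the aryloxy-bearing carbon, C9'' the CH2O carbon.

Assumption on step 7: the (S)-BINOL titanium catalyst is taken to direct the diene to the Si face of an aromatic aldehyde, by analogy with related additions to benzaldehyde-type substrates. Induction is catalyst-controlled, so the antipodal ligand is used if a trial on 3,4,5-trimethoxybenzaldehyde shows the opposite sense.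

Remark on the key step: the mixed benzyl/trimethylsilyl ketal created at C5 should collapse with loss of benzyl alcohol, because the more basic oxygen leaves and silicon is shed afterwards, as with mixed silyl ketene acetals and haloquinones. Ring A is therefore written as the free 5,7-diol. Any 5-O-benzyl ether formed by the alternative loss of silanol is debenzylated in the last step and converges on the target, which is why the benzyl ester is kept in the diene.

Remark on the aldehyde: the formyl group would not survive boron enolisation, so it is carried as an aryl bromide and unmasked in one step.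

**Route**

Step 1
Reactants: 1 4-bromo-2,6-dimethoxyphenol; 2 bromoacetic acid
Product: 3 (4-bromo-2,6-dimethoxyphenoxy)acetic acid
Conditions: NaH (2.3 equiv), THF, 0 → 65 °C; then aq HCl
Reagents that add atoms: none
Why: Williamson ether synthesis, in which the sodium phenoxide displaces bromide from sodium bromoacetate by SN2 and no stereocentre is involved.

Step 2
Reactants: 3 (4-bromo-2,6-dimethoxyphenoxy)acetic acid; 4 (S)-4-benzyloxazolidin-2-one
Product: 6 (S)-4-benzyl-3-[(4-bromo-2,6-dimethoxyphenoxy)acetyl]oxazolidin-2-one, via mixed pivalic anhydride 5 (not isolated)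
Conditions: PivCl, Et3N, THF, −20 °C; then 4, LiCl, −20 °C → rt
Reagents that add atoms: none
Why: N-acylation of an oxazolidinone through a mixed anhydride, in which LiCl activates the auxiliary and the bulk of the pivaloyl carbonyl steers attack to the aryloxyacetyl carbonyl.

Step 3
Reactants: 6 (S)-4-benzyl-3-[(4-bromo-2,6-dimethoxyphenoxy)acetyl]oxazolidin-2-one; 7 4-(benzyloxy)benzaldehyde
Product: 9 (S)-4-benzyl-3-[(2S,3R)-3-[4-(benzyloxy)phenyl]-2-(4-bromo-2,6-dimethoxyphenoxy)-3-hydroxypropanoyl]oxazolidin-2-one, via boron Z-enolate 8 (not isolated)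
Conditions: Bu2BOTf, Et3N, CH2Cl2, −78 → 0 °C; 7, −78 → 0 °C; then pH 7 buffer, MeOH, 30% H2O2, 0 °C
Reagents that add atoms: none
Why: Evans syn-aldol reaction, in which the Z-boron enolate reacts through a Zimmerman–Traxler chair on the face away from the (S)-benzyl group and should set C8'' and C7'' together as the syn (2S,3R) pair, which is the (7''R,8''R)-threo relationship of the target and the outcome known for aryloxyacetyl imides.

Step 4
Reactants: 9 the aldol adduct
Product: 10 (1R,2R)-1-[4-(benzyloxy)phenyl]-2-(4-bromo-2,6-dimethoxyphenoxy)propane-1,3-diol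
Conditions: NaBH4, THF–H2O, 0 °C → rt
Reagents that add atoms: none
Why: Reductive cleavage of an N-acyloxazolidinone by borohydride takes the exocyclic carbonyl to the C9'' primary alcohol without touching either stereocentre or the aryl bromide and returns the auxiliary.

Step 5
Reactants: 10 the threo diol
Product: 11 Ar*–Br (5-bromo-1,3-dimethoxybenzene carrying the bis-TBS threo side chain on O2)
Conditions: TBSOTf (2.5 equiv), 2,6-lutidine, CH2Cl2, 0 °C
Reagents that add atoms: tert-butyldimethylsilyl triflate (TBSOTf), CC(C)(C)[Si](C)(C)OS(=O)(=O)C(F)(F)F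
Why: Silyl ether formation with the reactive triflate covers the primary and the hindered benzylic hydroxyl in one operation under buffered conditions that should not ionise C7''.

Step 6
Reactants: 11 Ar*–Br
Product: 13 Ar*–CHO (the side-chain-bearing 3,5-dimethoxybenzaldehyde), via aryllithium 12 (not isolated)
Conditions: n-BuLi, THF, −78 °C; DMF, −78 → 0 °C; sat. aq NH4Cl
Reagents that add atoms: N,N-dimethylformamide (DMF), CN(C)C=O
Why: Bromine–lithium exchange followed by formylation with DMF (Bouveault aldehyde synthesis) is faster at −78 °C than deprotonation of the benzyl or silyl ethers, as known for 3,4,5-trialkoxyphenyl bromides.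

Step 7
Reactants: 13 Ar*–CHO; 14 Danishefsky's diene, (E)-1-methoxy-3-(trimethylsilyloxy)buta-1,3-diene
Product: 16 (2S)-2-Ar*-2,3-dihydro-4H-pyran-4-one, via Mukaiyama aldol adduct 15 (not isolated)
Conditions: (S)-BINOL (20 mol %), Ti(OiPr)4 (10 mol %), 4 Å sieves, Et2O, −20 °C; then CF3CO2H (0.3 equiv), CH2Cl2, 0 °C
Reagents that add atoms: none
Why: Catalytic asymmetric hetero-Diels–Alder reaction in its Mukaiyama-aldol/cyclisation form, in which the titanium BINOLate should direct the diene to the Si face of the aldehyde and set C2 as S under catalyst control (the side-chain centres are remote), after which acid closes the ring with loss of methanol.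

Step 8
Reactants: 16 (2S)-2-Ar*-2,3-dihydro-4H-pyran-4-one
Product: 18 (2S)-2-Ar*-5-(p-tolylthio)-2,3-dihydro-4H-pyran-4-one, via chlorosulfide adduct 17 (not isolated)
Conditions: p-TolSH, NCS, CH2Cl2, 0 °C (forms p-TolSCl); add to 16, CH2Cl2, −78 → 0 °C; then Et3N, 0 °C
Reagents that add atoms: p-thiocresol, Cc1ccc(S)cc1 (converted in the flask into p-toluenesulfenyl chloride, Cc1ccc(SCl)cc1)
Why: Electrophilic sulfenylation by sulfenyl chloride addition and dehydrochlorination, known for enones and enol ethers, works here because C5 is the nucleophilic carbon of the O1–C6=C5 enol ether, chloride is taken up at C6, and Et3N removes HCl through the acidic C5–H without enolising C3.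

Step 9
Reactants: 18 the 5-(p-tolylthio)dihydropyranone
Product: 19 (2S)-2-Ar*-5-(p-tolylsulfinyl)-2,3-dihydro-4H-pyran-4-one (both sulfur epimers; used together)
Conditions: mCPBA (1.0 equiv), CH2Cl2, −78 → −30 °C
Reagents that add atoms: meta-chloroperoxybenzoic acid (mCPBA), O=C(OO)c1cccc(Cl)c1
Why: Chemoselective sulfide-to-sulfoxide oxidation with one equivalent of peracid succeeds because sulfur is far more nucleophilic than the acceptor-substituted C5=C6 bond, and the unselective new sulfur centre is harmless since sulfur is expelled in step 12.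

Step 10
Reactants: 20 benzyl acetoacetate
Product: 21 benzyl 3-(trimethylsilyloxy)but-2-enoate (alkene geometry irrelevant)
Conditions: TMSCl, Et3N, hexane, rt
Reagents that add atoms: chlorotrimethylsilane (TMSCl), C[Si](C)(C)Cl
Why: O-silylation of a β-keto ester enol under soft enolisation is the standard first stage of Chan-type diene synthesis.

Step 11
Reactants: 21 benzyl 3-(trimethylsilyloxy)but-2-enoate
Product: 23 1-benzyloxy-1,3-bis(trimethylsilyloxy)buta-1,3-diene, via lithium dienolate 22 (not isolated)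
Conditions: LDA, THF, −78 °C; TMSCl, −78 °C → rt; filtration under argon, used crude
Reagents that add atoms: chlorotrimethylsilane (TMSCl), C[Si](C)(C)Cl
Why: γ-Deprotonation of the vinylogous ester gives the extended dienolate, which the hard chlorosilane silylates on oxygen, the established second stage of Chan-type diene synthesis.

Step 12
Reactants: 19 (2S)-2-Ar*-5-(p-tolylsulfinyl)-2,3-dihydro-4H-pyran-4-one; 23 1-benzyloxy-1,3-bis(trimethylsilyloxy)buta-1,3-diene
Product: 26 (2S)-2-Ar*-5,7-dihydroxychroman-4-one (protected flavanone), via cis-fused cycloadduct 24 (not isolated), via cyclohexadiene ketal 25 (not isolated)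
Conditions: 23 (3 equiv, in portions), dry degassed toluene, Ar, rt → 90 °C; then cool, THF–dilute aq HCl, 0 °C
Reagents that add atoms: none
Why: Proposed new method: the CH2 terminus of electron-rich diene 23 attacks C6 of 19, the β-carbon of both the enone and the vinyl sulfoxide, and the ketene-acetal carbon bonds to the sulfinyl-bearing C5, in one asynchronous [4+2] event or as Mukaiyama–Michael addition followed by closure, giving cis-fused 24. Ring A is thereby closed as a six-membered carbocycle by [4+2] cycloaddition, C8–C8a forming ahead of C4a–C5. Because addition is suprafacial the sulfinyl group and H8a are syn in 24, so pericyclic syn-elimination of p-toluenesulfenic acid on heating restores C4a=C8a (25) while the medium is still neutral, which closes off β-elimination of O1, and dilute acid then ionises the C5 ketal with departure of benzyl alcohol, C8 loses a proton and both O–SiMe3 bonds hydrolyse to leave the arene. The closest known reaction type is the cycloaddition–elimination–aromatisation of Brassard- and Chan-type dienes with halo- or sulfinylquinones and with 3-acceptor-substituted chromones (xanthone synthesis), whereas a non-benzo-fused dihydropyranone has not served as the two-carbon partner. No new stereocentre survives, since C4a, C5 and C8a of 24 are all flattened, so facial and endo/exo selectivity and the sulfur configuration are irrelevant, and C2 is preserved because C3 is never enolised. The one selectivity required is regiochemical, and it is secured by matched polarisation, the donor O1 on C6 and the C=O and S=O acceptors on C5 facing the 1,3-dioxygenated diene, which places oxygen on C5 and C7.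

Step 13
Reactants: 26 the bis-TBS flavanone
Product: 27 (2S)-2-(4-{[(1R,2R)-1-[4-(benzyloxy)phenyl]-1,3-dihydroxypropan-2-yl]oxy}-3,5-dimethoxyphenyl)-5,7-dihydroxychroman-4-one
Conditions: HF·pyridine, pyridine, THF, 0 °C → rt (plastic vessel)
Reagents that add atoms: none
Why: Fluoride-mediated desilylation in a buffered, weakly acidic medium removes both TBS ethers while avoiding the base-induced flavanone–chalcone opening that would scramble C2 and the strong acid that could ionise C7'', and the remaining 4''-O-benzyl group blocks quinone methide formation.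

Step 14
Reactants: 27 the mono-benzyl flavanone
Product: 28 CNP0263993.1, (2S)-5,7-dihydroxy-2-(4-{[(1R,2R)-1,3-dihydroxy-1-(4-hydroxyphenyl)propan-2-yl]oxy}-3,5-dimethoxyphenyl)chroman-4-one
Conditions: H2 (1 atm), Pd/C (10 wt %), EtOAc, rt
Reagents that add atoms: none
Why: Catalytic hydrogenolysis of an aryl benzyl ether under neutral conditions is much faster than cleavage of the C7''–OH or C2–O1 benzylic bonds or reduction of the chelated C4 ketone, as in routine debenzylation of flavanones and arylglycerol aryl ethers.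

**Compound list**

1 | 4-bromo-2,6-dimethoxyphenol | COc1cc(Br)cc(OC)c1O | starting material
2 | bromoacetic acid | OC(=O)CBr | starting material
3 | (4-bromo-2,6-dimethoxyphenoxy)acetic acid | COc1cc(Br)cc(OC)c1OCC(=O)O | intermediate
4 | (S)-4-benzyloxazolidin-2-one | O=C1N[C@@H](Cc2ccccc2)CO1 | starting material
5 | (4-bromo-2,6-dimethoxyphenoxy)acetic pivalic anhydride | COc1cc(Br)cc(OC)c1OCC(=O)OC(=O)C(C)(C)C | intermediate
6 | (S)-4-benzyl-3-[(4-bromo-2,6-dimethoxyphenoxy)acetyl]oxazolidin-2-one | COc1cc(Br)cc(OC)c1OCC(=O)N1C(=O)OC[C@@H]1Cc1ccccc1 | intermediate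
7 | 4-(benzyloxy)benzaldehyde | O=Cc1ccc(OCc2ccccc2)cc1 | starting material
8 | (Z)-dibutylboron enolate of 6 | COc1cc(Br)cc(OC)c1O/C=C(\OB(CCCC)CCCC)N1C(=O)OC[C@@H]1Cc1ccccc1 | intermediate
9 | (S)-4-benzyl-3-[(2S,3R)-3-[4-(benzyloxy)phenyl]-2-(4-bromo-2,6-dimethoxyphenoxy)-3-hydroxypropanoyl]oxazolidin-2-one | COc1cc(Br)cc(OC)c1O[C@H](C(=O)N1C(=O)OC[C@@H]1Cc1ccccc1)[C@H](O)c1ccc(OCc2ccccc2)cc1 | intermediate
10 | (1R,2R)-1-[4-(benzyloxy)phenyl]-2-(4-bromo-2,6-dimethoxyphenoxy)propane-1,3-diol | COc1cc(Br)cc(OC)c1O[C@H](CO)[C@H](O)c1ccc(OCc2ccccc2)cc1 | intermediate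
11 | Ar*–Br | COc1cc(Br)cc(OC)c1O[C@H](CO[Si](C)(C)C(C)(C)C)[C@H](O[Si](C)(C)C(C)(C)C)c1ccc(OCc2ccccc2)cc1 | intermediate
12 | Ar*–Li | COc1cc([Li])cc(OC)c1O[C@H](CO[Si](C)(C)C(C)(C)C)[C@H](O[Si](C)(C)C(C)(C)C)c1ccc(OCc2ccccc2)cc1 | intermediate
13 | Ar*–CHO | COc1cc(C=O)cc(OC)c1O[C@H](CO[Si](C)(C)C(C)(C)C)[C@H](O[Si](C)(C)C(C)(C)C)c1ccc(OCc2ccccc2)cc1 | intermediate
14 | Danishefsky's diene | CO/C=C/C(=C)O[Si](C)(C)C | starting material
15 | (1E,5S)-5-Ar*-1-methoxy-5-(trimethylsilyloxy)pent-1-en-3-one | COc1cc([C@H](CC(=O)/C=C/OC)O[Si](C)(C)C)cc(OC)c1O[C@H](CO[Si](C)(C)C(C)(C)C)[C@H](O[Si](C)(C)C(C)(C)C)c1ccc(OCc2ccccc2)cc1 | intermediate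
16 | (2S)-2-Ar*-2,3-dihydro-4H-pyran-4-one | COc1cc([C@@H]2CC(=O)C=CO2)cc(OC)c1O[C@H](CO[Si](C)(C)C(C)(C)C)[C@H](O[Si](C)(C)C(C)(C)C)c1ccc(OCc2ccccc2)cc1 | intermediate
17 | (2S)-2-Ar*-6-chloro-5-(p-tolylthio)tetrahydropyran-4-one (C5 and C6 transient, mixture) | COc1cc([C@@H]2CC(=O)C(Sc3ccc(C)cc3)C(Cl)O2)cc(OC)c1O[C@H](CO[Si](C)(C)C(C)(C)C)[C@H](O[Si](C)(C)C(C)(C)C)c1ccc(OCc2ccccc2)cc1 | intermediate
18 | (2S)-2-Ar*-5-(p-tolylthio)-2,3-dihydro-4H-pyran-4-one | COc1cc([C@@H]2CC(=O)C(Sc3ccc(C)cc3)=CO2)cc(OC)c1O[C@H](CO[Si](C)(C)C(C)(C)C)[C@H](O[Si](C)(C)C(C)(C)C)c1ccc(OCc2ccccc2)cc1 | intermediate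
19 | (2S)-2-Ar*-5-(p-tolylsulfinyl)-2,3-dihydro-4H-pyran-4-one (one sulfur epimer drawn, both form and both serve) | COc1cc([C@@H]2CC(=O)C([S@@](=O)c3ccc(C)cc3)=CO2)cc(OC)c1O[C@H](CO[Si](C)(C)C(C)(C)C)[C@H](O[Si](C)(C)C(C)(C)C)c1ccc(OCc2ccccc2)cc1 | intermediate
20 | benzyl acetoacetate | CC(=O)CC(=O)OCc1ccccc1 | starting material
21 | benzyl 3-(trimethylsilyloxy)but-2-enoate (E drawn, geometry irrelevant) | C/C(O[Si](C)(C)C)=C\C(=O)OCc1ccccc1 | intermediate
22 | lithium dienolate of 21 | C=C(O[Si](C)(C)C)/C=C(/OCc1ccccc1)O[Li] | intermediate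
23 | 1-benzyloxy-1,3-bis(trimethylsilyloxy)buta-1,3-diene | C=C(O[Si](C)(C)C)/C=C(/OCc1ccccc1)O[Si](C)(C)C | intermediate
24 | (2S)-2-Ar*-5-(benzyloxy)-4a-(p-tolylsulfinyl)-5,7-bis(trimethylsilyloxy)-2,3,4a,5,8,8a-hexahydro-4H-chromen-4-one (cis-fused; C4a, C5, C8a and S transient, mixture) | COc1cc([C@@H]2CC(=O)C3(S(=O)c4ccc(C)cc4)C(O2)CC(O[Si](C)(C)C)=CC3(OCc4ccccc4)O[Si](C)(C)C)cc(OC)c1O[C@H](CO[Si](C)(C)C(C)(C)C)[C@H](O[Si](C)(C)C(C)(C)C)c1ccc(OCc2ccccc2)cc1 | intermediate
25 | (2S)-2-Ar*-5-(benzyloxy)-5,7-bis(trimethylsilyloxy)-2,3,5,8-tetrahydro-4H-chromen-4-one (C5 transient) | COc1cc([C@@H]2CC(=O)C3=C(O2)CC(O[Si](C)(C)C)=CC3(OCc4ccccc4)O[Si](C)(C)C)cc(OC)c1O[C@H](CO[Si](C)(C)C(C)(C)C)[C@H](O[Si](C)(C)C(C)(C)C)c1ccc(OCc2ccccc2)cc1 | intermediate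
26 | (2S)-2-Ar*-5,7-dihydroxychroman-4-one | COc1cc([C@@H]2CC(=O)c3c(O)cc(O)cc3O2)cc(OC)c1O[C@H](CO[Si](C)(C)C(C)(C)C)[C@H](O[Si](C)(C)C(C)(C)C)c1ccc(OCc2ccccc2)cc1 | intermediate
27 | (2S)-2-(4-{[(1R,2R)-1-[4-(benzyloxy)phenyl]-1,3-dihydroxypropan-2-yl]oxy}-3,5-dimethoxyphenyl)-5,7-dihydroxychroman-4-one | COc1cc([C@@H]2CC(=O)c3c(O)cc(O)cc3O2)cc(OC)c1O[C@H](CO)[C@H](O)c1ccc(OCc2ccccc2)cc1 | intermediate
28 | CNP0263993.1, (2S)-5,7-dihydroxy-2-(4-{[(1R,2R)-1,3-dihydroxy-1-(4-hydroxyphenyl)propan-2-yl]oxy}-3,5-dimethoxyphenyl)chroman-4-one | COc1cc([C@@H]2CC(=O)c3c(O)cc(O)cc3O2)cc(OC)c1O[C@H](CO)[C@H](O)c1ccc(O)cc1 | target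

**Step count**

Total: 14 steps.
Longest linear sequence: 12 steps (steps 1–9, then 12–14). The diene branch (steps 10–11) is convergent.

**Steps most likely to fail**

1. Step 12 (the labelled step).
   - What may go wrong: the diene may add to C6 in a purely stepwise Michael sense. The resulting enolate may then expel O1, opening ring C and diverting material into an aldol-type closure through the central acetoacetate carbon. Silyl transfer to the sulfinyl oxygen (Pummerer-type activation) or thermal decay of the diene may also outrun cycloaddition.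
   - Fallback (known chemistry, ring A bought rather than built): it sets out from 11 and rejoins the route at 28. Lithiation of 11 as in step 6 and trapping with B(OiPr)3, then aqueous NH4Cl, should give the arylboronic acid F1. Commercial 5,7-dihydroxychromone is dibenzylated (BnBr, K2CO3, DMF, 60 °C) to 5,7-bis(benzyloxy)-4H-chromen-4-one F2. Rhodium-catalysed asymmetric 1,4-addition of F1 to F2, an established entry to flavanones, should give the tribenzyl bis-silyl flavanone F3. Its conditions are [Rh(OH)(cod)]2, an electron-poor MeO-BIPHEP-type bisphosphine with the antipode chosen for 2S, toluene, rt. HF·pyridine as in step 13 gives the tribenzyl diol F4. Hydrogenolysis as in step 14 removes all three benzyl groups and delivers 28.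

2. Step 8.
   - What may go wrong: attack of the sulfenyl chloride on the acceptor-deactivated enol ether may be slow. Sulfenylation of the electron-rich arenes or HCl-induced loss of silyl groups could then compete.
   - Fallback (halogenation and cross-coupling in place of direct sulfenylation): it sets out from 16 and rejoins at 18. Electrophilic α-iodination (I2, pyridine, CH2Cl2, rt), well known for dihydropyranones, should give the 5-iodo-dihydropyranone F5. Base-free Migita-type C–S coupling with tributyl(p-tolylthio)stannane (Pd(PPh3)4, toluene, 90 °C) then gives 18. No free thiolate is present that could add to C6.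

3. Step 7.
   - What may go wrong: facial selectivity may be poor or turnover low with a bulky aldehyde whose many ether oxygens can bind titanium. Partial silyl loss may occur during the acid-induced ring closure.
   - Fallback (open-chain carbinol set by asymmetric reduction, ring C closed by a one-carbon insertion): it sets out from 13 and rejoins at 19, so steps 8 and 9 are bypassed as well. Roskamp homologation of 13 (ethyl diazoacetate, cat. SnCl2, CH2Cl2) should give the β-keto ester F6. Noyori transfer hydrogenation (RuCl[(S,S)-TsDPEN](p-cymene), HCO2H–Et3N, rt) should give the (3S)-β-hydroxy ester F7. Acylation of lithiated methyl p-tolyl sulfoxide (LDA, THF, −78 → 0 °C, excess carbanion) gives the hydroxy β-keto sulfoxide F8. Condensation with DMF dimethyl acetal (toluene, rt) gives the enaminone F9. Mild acid (PPTS, CH2Cl2) then closes the ring by attack of the C2 hydroxyl with loss of dimethylamine to give 19. This is the ring synthesis known for δ-hydroxy-β-keto esters and for 3-sulfinylchromones.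

**Further compounds**

F1 | step 12 | Ar*–B(OH)2 | COc1cc(B(O)O)cc(OC)c1O[C@H](CO[Si](C)(C)C(C)(C)C)[C@H](O[Si](C)(C)C(C)(C)C)c1ccc(OCc2ccccc2)cc1
F2 | step 12 | 5,7-bis(benzyloxy)-4H-chromen-4-one | O=c1ccoc2cc(OCc3ccccc3)cc(OCc3ccccc3)c12
F3 | step 12 | (2S)-2-Ar*-5,7-bis(benzyloxy)chroman-4-one | COc1cc([C@@H]2CC(=O)c3c(OCc4ccccc4)cc(OCc4ccccc4)cc3O2)cc(OC)c1O[C@H](CO[Si](C)(C)C(C)(C)C)[C@H](O[Si](C)(C)C(C)(C)C)c1ccc(OCc2ccccc2)cc1
F4 | step 12 | (2S)-5,7-bis(benzyloxy)-2-(4-{[(1R,2R)-1-[4-(benzyloxy)phenyl]-1,3-dihydroxypropan-2-yl]oxy}-3,5-dimethoxyphenyl)chroman-4-one | COc1cc([C@@H]2CC(=O)c3c(OCc4ccccc4)cc(OCc4ccccc4)cc3O2)cc(OC)c1O[C@H](CO)[C@H](O)c1ccc(OCc2ccccc2)cc1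
F5 | step 8 | (2S)-2-Ar*-5-iodo-2,3-dihydro-4H-pyran-4-one | COc1cc([C@@H]2CC(=O)C(I)=CO2)cc(OC)c1O[C@H](CO[Si](C)(C)C(C)(C)C)[C@H](O[Si](C)(C)C(C)(C)C)c1ccc(OCc2ccccc2)cc1
F6 | step 7 | ethyl 3-Ar*-3-oxopropanoate | COc1cc(C(=O)CC(=O)OCC)cc(OC)c1O[C@H](CO[Si](C)(C)C(C)(C)C)[C@H](O[Si](C)(C)C(C)(C)C)c1ccc(OCc2ccccc2)cc1
F7 | step 7 | ethyl (3S)-3-Ar*-3-hydroxypropanoate | COc1cc([C@@H](O)CC(=O)OCC)cc(OC)c1O[C@H](CO[Si](C)(C)C(C)(C)C)[C@H](O[Si](C)(C)C(C)(C)C)c1ccc(OCc2ccccc2)cc1
F8 | step 7 | (4S)-4-Ar*-4-hydroxy-1-(p-tolylsulfinyl)butan-2-one (sulfur epimers) | COc1cc([C@@H](O)CC(=O)CS(=O)c2ccc(C)cc2)cc(OC)c1O[C@H](CO[Si](C)(C)C(C)(C)C)[C@H](O[Si](C)(C)C(C)(C)C)c1ccc(OCc2ccccc2)cc1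
F9 | step 7 | (5S)-5-Ar*-1-(dimethylamino)-5-hydroxy-2-(p-tolylsulfinyl)pent-1-en-3-one (sulfur epimers) | COc1cc([C@@H](O)CC(=O)C(=CN(C)C)S(=O)c2ccc(C)cc2)cc(OC)c1O[C@H](CO[Si](C)(C)C(C)(C)C)[C@H](O[Si](C)(C)C(C)(C)C)c1ccc(OCc2ccccc2)cc1
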